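The ten-membered carbocycle is unveiled, not closed: C5 and C10 lie 1,6 across it, so a C5–C10 bond turns it into a cis-fused decalin (ring A: C1–C5, C10; ring B: C5–C10). In one operation the C10 alkoxide of an α-3,4-epoxy-4-methyldecalin-10-ol cleaves that bond and delivers the C10 ketone, the Z C4=C5 alkene and the C3 carbinol, with C6, C7 and C8 already set on ring B. The precursor 20 carries C1 and C6 PMB ethers, a C7 tert-butyl acetate arm and a C8 TES ether; C1–O stands trans to C10–OH so that the later methyl addition at C10 is chelate-controlled.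

Key step: step 13

Remark on numbering: germacrane numbers are used from compound 6 on; β is the face of C5–H in the decalin, α the opposite face, and the SMILES strings define the stereochemistry (PMB = 4-methoxybenzyl, TBS = tert-butyldimethylsilyl, TES = triethylsilyl, TMS = trimethylsilyl).

Remark on C1: C1 is carried as the α-ether (1S in 20 and 21), trans to the C10 oxygen, because chelate-controlled methyl addition to the 1β-epimer of ketone 22 would give the C10 epimer of the target.

Remark on step 3: the catalyst antipode named is the one expected from the accepted pre-transition-state model; its mirror image would give ent-6 and would then be exchanged.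

Step 1
Reactants: 1 (E)-4-methoxybut-3-en-2-one; 2 4-methoxybenzyl alcohol
Product: 3 (E)-4-(4-methoxybenzyloxy)but-3-en-2-one
Conditions: pyridinium p-toluenesulfonate (cat.), toluene, 80 °C, reduced pressure (MeOH removed)
Reagents that add atoms: none
Why: Acid-catalysed vinylogous transesterification (conjugate addition–elimination on the β-alkoxy enone) driven by removal of methanol; the E enone is the thermodynamic isomer.

Step 2
Reactants: 3 (E)-4-(4-methoxybenzyloxy)but-3-en-2-one
Product: 4 (E)-1-(4-methoxybenzyloxy)-3-(tert-butyldimethylsilyloxy)buta-1,3-diene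
Conditions: tBuMe2SiOTf, Et3N, Et2O, 0 °C
Reagents that add atoms: tert-butyldimethylsilyl triflate, CC(C)(C)[Si](C)(C)OS(=O)(=O)C(F)(F)F
Why: Silyl enol ether formation by soft enolisation of the methyl ketone gives the 1-alkoxy-3-silyloxy diene with the E enol ether retained.

Step 3
Reactants: 4 (E)-1-(4-methoxybenzyloxy)-3-(tert-butyldimethylsilyloxy)buta-1,3-diene; 5 methyl (E)-4-oxopent-2-enoate
Product: 6 methyl 5α-acetyl-6α-(PMB-oxy)-8-(TBS-oxy)cyclohex-7-ene-10β-carboxylate (ring B)
Conditions: (S)-3,3-diphenyl-1-(o-tolyl)tetrahydropyrrolo[1,2-c][1,3,2]oxazaborole·HNTf2 (20 mol%), CH2Cl2, −78 °C; Et3N quench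
Reagents that add atoms: none
Why: Catalytic enantioselective Diels–Alder reaction: the cationic boron Lewis acid binds the ketone, so the nucleophilic CH2 terminus (C9) bonds to the enone β-carbon (C10), the acetyl group reacts endo and places C6–OPMB cis to it, the E dienophile fixes acetyl and ester trans, and the catalyst shields one enone face to set the absolute configuration of C5 and C6 (C10 is reset in step 5).

Step 4
Reactants: 6 methyl 5α-acetyl-6α-(PMB-oxy)-8-(TBS-oxy)cyclohex-7-ene-10β-carboxylate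
Product: 7 methyl 5α-isopropenyl-6α-(PMB-oxy)-8-(TBS-oxy)cyclohex-7-ene-10β-carboxylate
Conditions: Tebbe reagent Cp2Ti(μ-Cl)(μ-CH2)AlMe2, pyridine (cat.), THF–toluene, −40 → 0 °C
Reagents that add atoms: Tebbe reagent Cp2Ti(μ-Cl)(μ-CH2)AlMe2 (Cl→Al dative bond not drawn), C[Al](C)C[Ti](Cl)(C1C=CC=C1)C1C=CC=C1
Why: Tebbe methylenation converts the ketone well before the ester and is non-basic, so the epimerisable C5 centre and the β-alkoxy ketone are not enolised.

Step 5
Reactants: 7 methyl 5α-isopropenyl-6α-(PMB-oxy)-8-(TBS-oxy)cyclohex-7-ene-10β-carboxylate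
Product: 8 methyl 10β-hydroxy-5α-isopropenyl-6α-(PMB-oxy)-8-(TBS-oxy)cyclohex-7-ene-10α-carboxylate
Conditions: LiN(iPr)2, THF, −78 °C; then 2-(phenylsulfonyl)-3-phenyloxaziridine, −78 °C; aq. NH4Cl
Reagents that add atoms: 2-(phenylsulfonyl)-3-phenyloxaziridine, O=S(=O)(N1OC1c1ccccc1)c1ccccc1
Why: Ester enolate α-hydroxylation with an N-sulfonyloxaziridine; the oxidant meets the planar C10 enolate anti to the α-oriented isopropenyl and OPMB groups, so the hydroxyl enters β (cis to C5–H) and the ester ends cis to the isopropenyl group.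

Step 6
Reactants: 8 methyl 10β-hydroxy-5α-isopropenyl-6α-(PMB-oxy)-8-(TBS-oxy)cyclohex-7-ene-10α-carboxylate
Product: 10 1-[10β-hydroxy-5α-isopropenyl-6α-(PMB-oxy)-8-(TBS-oxy)cyclohex-7-en-10α-yl]but-3-en-1-ol (1α-OH; anti to C10–OH), via α-hydroxy aldehyde 9 (not isolated)
Conditions: iBu2AlH (2.2 equiv), CH2Cl2, −78 °C; then CH2=CHCH2MgBr (3 equiv), Et2O, −78 → −20 °C
Reagents that add atoms: allylmagnesium bromide, C=CC[Mg]Br
Why: One-pot partial reduction of the α-hydroxy ester to the chelated aluminium hemiacetal and chelation-controlled allyl Grignard addition to the released aldehyde; allyl attacks the five-membered chelate (C10–O and C1=O on the metal) from the side of C9, not the branched C5, which sets C1 with its oxygen anti to the C10 hydroxyl.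

Step 7
Reactants: 10 1-[10β-hydroxy-5α-isopropenyl-6α-(PMB-oxy)-8-(TBS-oxy)cyclohex-7-en-10α-yl]but-3-en-1-ol
Product: 12 1α-PMB ether 10β-TMS ether of 10, via C1 PMB ether 11 (not isolated)
Conditions: NaH (2.2 equiv), 4-MeOC6H4CH2Br, tetrabutylammonium iodide (cat.), THF–DMF, 0 °C; then Me3SiCl
Reagents that add atoms: 4-methoxybenzyl bromide, COc1ccc(CBr)cc1; chlorotrimethylsilane, C[Si](C)(C)Cl
Why: Williamson etherification of the less hindered secondary alkoxide followed by in situ O-silylation of the remaining tertiary alkoxide, which shields that hydroxyl from the carbenoid of step 9.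

Step 8
Reactants: 12 1α-PMB ether 10β-TMS ether of 10
Product: 13 cis-fused 4-methylocta-3,7-diene (octalin) with 1α-OPMB; 6α-OPMB; 8-OTBS enol ether; 10β-OTMS; 5β-H
Conditions: second-generation Grubbs catalyst (H2IMes)(PCy3)Cl2Ru=CHPh (5 mol%), CH2Cl2, 40 °C
Reagents that add atoms: none
Why: Ring-closing olefin metathesis of the vinyl and isopropenyl groups, which are cis on ring B, closes ring A as the cis-fused octalin with the trisubstituted C3=C4 alkene; the trisubstituted silyl enol ether is a bystander.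

Step 9
Reactants: 13 cis-fused 4-methylocta-3,7-diene with 1α-OPMB; 6α-OPMB; 8-OTBS; 10β-OTMS; 14 tert-butyl diazoacetate
Product: 16 tert-butyl 2-[1α,6α-bis(PMB-oxy)-10β-hydroxy-4-methyl-8-oxo-cis-octal-3-en-7β-yl]acetate, via siloxycyclopropane 15 (not isolated)
Conditions: Rh2(OAc)4 (1 mol%), CH2Cl2, rt, slow addition of 14; then Et3N·3HF, THF, 0 °C
Reagents that add atoms: none
Why: Rhodium-carbenoid cyclopropanation of the electron-rich silyl enol ether (much faster than attack on the trisubstituted C3=C4 alkene) and fluoride-induced opening of the donor–acceptor siloxycyclopropane give the γ-keto ester regiospecifically at C7 without a basic enolate, so the β-OPMB group is not eliminated, and also free the C10 hydroxyl; C7 is epimerisable and settles with the arm trans to the C6 ether (β).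

Step 10
Reactants: 16 tert-butyl 2-[1α,6α-bis(PMB-oxy)-10β-hydroxy-4-methyl-8-oxo-cis-octal-3-en-7β-yl]acetate
Product: 17 tert-butyl 2-[1α,6α-bis(PMB-oxy)-8β,10β-dihydroxy-4-methyl-cis-octal-3-en-7β-yl]acetate
Conditions: Et2BOMe, THF–MeOH (4:1), −78 °C; NaBH4; MeOH/AcOH work-up
Reagents that add atoms: none
Why: Narasaka–Prasad reduction: the boron chelate between the C10 hydroxyl and the C8 carbonyl blocks the β-axial trajectory, so hydride enters equatorially and gives the 8β-alcohol, syn to C10–OH and cis to the C7 arm; the tert-butyl ester does not lactonise onto it.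

Step 11
Reactants: 17 tert-butyl 2-[1α,6α-bis(PMB-oxy)-8β,10β-dihydroxy-4-methyl-cis-octal-3-en-7β-yl]acetate
Product: 18 8β-TES ether of 17 (C10–OH free)
Conditions: Et3SiCl, imidazole, DMF, 0 °C
Reagents that add atoms: chlorotriethylsilane, CC[Si](Cl)(CC)CC
Why: Selective silylation of the secondary C8 hydroxyl; the tertiary C10 hydroxyl does not react with a silyl chloride under these conditions.

Step 12
Reactants: 18 8β-TES ether of 17
Product: 20 cis-fused 3α,4α-epoxy-4β-methyldecalin-10β-ol with 1α-OPMB; 6α-OPMB; 7β-CH2CO2tBu; 8β-OTES; 5β-H, via bromohydrin 19 (not isolated)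
Conditions: N-bromosuccinimide, NaHCO3, THF–H2O (3:1), 0 °C; then K2CO3, MeOH, 0 °C → rt
Reagents that add atoms: water, O; N-bromosuccinimide, O=C1CCC(=O)N1Br (bromine only in 19)
Why: Halohydrin formation and base closure: the bromonium ion forms on the convex β face, water opens it trans from the α face, and intramolecular SN2 displacement of bromide then gives the α-epoxide, which is the face opposite to the one direct peracid epoxidation would take; C3 and C4 are set by this anti addition–inversion sequence.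

Step 13
Reactants: 20 cis-fused 3α,4α-epoxy-4β-methyldecalin-10β-ol with 1α-OPMB; 6α-OPMB; 7β-CH2CO2tBu; 8β-OTES
Product: 21 (Z)-3α-hydroxy-4-methylcyclodec-4-en-10-one with 1α-OPMB; 6α-OPMB; 7β-CH2CO2tBu; 8β-OTES
Conditions: Ti(OiPr)4 (2 equiv), toluene, 25 → 70 °C; aqueous tartrate work-up
Reagents that add atoms: none
Why: Ti(OiPr)4 exchanges onto the C10 hydroxyl and the alkoxide drives a concerted Grob fragmentation of the 3,4-epoxy alcohol, in which the C5–C10 σ bond breaks as the C10 carbonyl and the C4=C5 π bond form and the epoxide C4–O bond leaves as the C3 alkoxide. The closest known reaction type is the titanium- or base-mediated fragmentation of bicyclic epoxy alcohols, and the Wharton fragmentation of decalin-1,3-diol monosulfonates, to medium-ring keto alkenes. No ring is closed by bond formation, so no closure mode applies: the ten-membered ring is revealed by cleaving the bond shared by rings A and B. No stereocentre is created: C3 keeps the epoxide C–O bond, and the Z geometry follows stereospecifically from the trans relation of the α-epoxide oxygen and the β C5–H, since the geometry that puts C5–C10 anti to C4–O (C6 pseudo-axial on ring A, possible only with the cis ring fusion) holds C3 and C6 syn. The step needs cleavage of C5–C10 and not of C1–C10 or C9–C10, and fragmentation in preference to epoxide opening by an external nucleophile; only C5–C10 is β to the leaving group and the non-nucleophilic titanium alkoxide supplies no competing nucleophile. Because C6–O and the C7 arm are axial on ring B in the reacting geometry and the epoxide limits the anti alignment, warming is expected to be needed.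

Step 14
Reactants: 21 (Z)-3α-hydroxy-4-methylcyclodec-4-en-10-one with 1α-OPMB; 6α-OPMB; 7β-CH2CO2tBu; 8β-OTES
Product: 22 3α-TBS ether of 21
Conditions: tBuMe2SiCl, imidazole, DMAP (cat.), DMF, rt
Reagents that add atoms: tert-butyldimethylsilyl chloride, CC(C)(C)[Si](C)(C)Cl
Why: Silylation of the secondary allylic C3 hydroxyl under non-enolising conditions protects it for the oxidations and the acylation that follow.

Step 15
Reactants: 22 3α-TBS ether of 21
Product: 24 10α-(TMS-oxy)-10β-methyl carbinol ether (10R) with 1α-OPMB; 3α-OTBS; 6α-OPMB; 7β-CH2CO2tBu; 8β-OTES, via tertiary carbinol 23 (not isolated)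
Conditions: MeMgBr (3 equiv), Et2O–CH2Cl2, −78 °C; then Me3SiOTf, 2,6-lutidine, −78 → 0 °C
Reagents that add atoms: methylmagnesium bromide, C[Mg]Br; trimethylsilyl triflate, C[Si](C)(C)OS(=O)(=O)C(F)(F)F
Why: Chelation-controlled Grignard addition: magnesium bridges the C10 carbonyl and the C1 ether oxygen and methyl adds to the face anti to C2, which gives the 10R carbinol (C10–O cis to C1–O on the ring), and the ketone reacts well before the tert-butyl ester at −78 °C; the alkoxide is capped in situ as its TMS ether.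

Step 16
Reactants: 24 10α-(TMS-oxy)-10β-methyl carbinol ether with 1α-OPMB; 3α-OTBS; 6α-OPMB; 7β-CH2CO2tBu; 8β-OTES
Product: 27 tert-butyl 2-substituted acrylate (C7 arm = C(=CH2)CO2tBu; all else as in 24), via Mannich base 25 (not isolated), via trimethylammonium iodide 26 (not isolated)
Conditions: LiN(iPr)2 (1.5 equiv), THF, −78 °C; CH2=NMe2+ I−, −78 → 0 °C; then MeI, THF–MeOH, rt; then NaHCO3 (aq), CH2Cl2
Reagents that add atoms: N,N-dimethylmethyleneiminium iodide (Eschenmoser's salt), C=[N+](C)C.[I-]; iodomethane, CI (methyl only in 26)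
Why: Mannich reaction of the tert-butyl ester lithium enolate, N-methylation and base-induced elimination of trimethylamine install the C13 methylene on the open-chain ester, where no ketone or lactone competes for the base; the transient C11 centre is lost in the elimination.

Step 17
Reactants: 27 tert-butyl 2-substituted acrylate
Product: 28 1α,6α-diol (both PMB ethers removed; 3α-OTBS; 8β-OTES; 10α-OTMS and acrylate retained)
Conditions: DDQ (2.6 equiv), CH2Cl2–pH 7 phosphate buffer (10:1), 0 °C → rt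
Reagents that add atoms: none
Why: Oxidative cleavage of both p-methoxybenzyl ethers by DDQ (benzylic hydride abstraction, then hydrolysis of the oxocarbenium ions); the C10 TMS ether prevents capture of the C1 oxocarbenium ion as a benzylidene acetal.

Step 18
Reactants: 28 1α,6α-diol
Product: 29 6α,12-olide: trans-fused α-methylene-γ-butyrolactone with 1α-OH; 3α-OTBS; 8β-OTES; 10α-OTMS
Conditions: KOtBu (0.2 equiv), THF, 0 °C
Reagents that add atoms: none
Why: Alkoxide-catalysed intramolecular transesterification (5-exo-trig attack of the C6 alkoxide on the tert-butyl ester) closes the trans-fused lactone, whereas conjugate addition to C13 would be a disfavoured 5-endo closure; no new stereocentre is formed.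

Step 19
Reactants: 29 6α,12-olide with 1α-OH
Product: 30 1-ketone of 29
Conditions: Dess–Martin periodinane, NaHCO3, CH2Cl2, 0 °C → rt
Reagents that add atoms: none
Why: Dess–Martin oxidation of the only free hydroxyl (secondary, C1) gives the ketone without base, so the β-silyloxy ketone and the α-methylene lactone are untouched.

Step 20
Reactants: 30 1-ketone of 29
Product: 31 8β,10α-diol (3α-OTBS retained)
Conditions: HF·pyridine, pyridine, THF, 0 °C
Reagents that add atoms: none
Why: Selective fluoride desilylation: the TES ether at C8 and the TMS ether at C10 are cleaved much faster than the secondary TBS ether at C3.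

Step 21
Reactants: 31 8β,10α-diol; 32 isovaleryl chloride
Product: 33 8β-isovalerate 3α-TBS ether
Conditions: pyridine, DMAP (cat.), CH2Cl2, 0 °C
Reagents that add atoms: none
Why: DMAP-catalysed acylation of the secondary C8 hydroxyl; the tertiary C10 hydroxyl is not acylated under these conditions.

Step 22
Reactants: 33 8β-isovalerate 3α-TBS ether
Product: 34 target CNP0406522.1
Conditions: HF·pyridine (excess), THF, 0 °C → rt
Reagents that add atoms: none
Why: Fluoride cleavage of the C3 TBS ether under acidic-buffered conditions that leave the β-hydroxy ketone, the ester and the α-methylene lactone intact.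

Compound list

1 | (E)-4-methoxybut-3-en-2-one | CO/C=C/C(C)=O | starting material
2 | 4-methoxybenzyl alcohol | COc1ccc(CO)cc1 | starting material
3 | (E)-4-(4-methoxybenzyloxy)but-3-en-2-one | COc1ccc(CO/C=C/C(C)=O)cc1 | intermediate
4 | (E)-1-(4-methoxybenzyloxy)-3-(tert-butyldimethylsilyloxy)buta-1,3-diene | COc1ccc(CO/C=C/C(=C)O[Si](C)(C)C(C)(C)C)cc1 | intermediate
5 | methyl (E)-4-oxopent-2-enoate | COC(=O)/C=C/C(C)=O | starting material
6 | methyl 5α-acetyl-6α-(PMB-oxy)-8-(TBS-oxy)cyclohex-7-ene-10β-carboxylate (acetyl cis to OPMB, trans to ester) | COC(=O)[C@@H]1[C@@H](C(C)=O)[C@@H](OCc2ccc(OC)cc2)C=C(O[Si](C)(C)C(C)(C)C)C1 | intermediate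
7 | methyl 5α-isopropenyl-6α-(PMB-oxy)-8-(TBS-oxy)cyclohex-7-ene-10β-carboxylate | COC(=O)[C@@H]1[C@@H](C(C)=C)[C@@H](OCc2ccc(OC)cc2)C=C(O[Si](C)(C)C(C)(C)C)C1 | intermediate
8 | methyl 10β-hydroxy-5α-isopropenyl-6α-(PMB-oxy)-8-(TBS-oxy)cyclohex-7-ene-10α-carboxylate | COC(=O)[C@@]1(O)[C@@H](C(C)=C)[C@@H](OCc2ccc(OC)cc2)C=C(O[Si](C)(C)C(C)(C)C)C1 | intermediate
9 | 10β-hydroxy-5α-isopropenyl-6α-(PMB-oxy)-8-(TBS-oxy)cyclohex-7-ene-10α-carbaldehyde | O=C[C@@]1(O)[C@@H](C(C)=C)[C@@H](OCc2ccc(OC)cc2)C=C(O[Si](C)(C)C(C)(C)C)C1 | intermediate (not isolated)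
10 | 1-[10β-hydroxy-5α-isopropenyl-6α-(PMB-oxy)-8-(TBS-oxy)cyclohex-7-en-10α-yl]but-3-en-1-ol, C1–OH anti to C10–OH | C=CC[C@H](O)[C@@]1(O)[C@@H](C(C)=C)[C@@H](OCc2ccc(OC)cc2)C=C(O[Si](C)(C)C(C)(C)C)C1 | intermediate
11 | C1 PMB ether of 10 (formed as its C10 sodium alkoxide) | C=CC[C@H](OCc2ccc(OC)cc2)[C@@]1(O)[C@@H](C(C)=C)[C@@H](OCc2ccc(OC)cc2)C=C(O[Si](C)(C)C(C)(C)C)C1 | intermediate (not isolated)
12 | 1α-PMB ether 10β-TMS ether of 10 | C=CC[C@H](OCc2ccc(OC)cc2)[C@@]1(O[Si](C)(C)C)[C@@H](C(C)=C)[C@@H](OCc2ccc(OC)cc2)C=C(O[Si](C)(C)C(C)(C)C)C1 | intermediate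
13 | cis-fused 4-methylocta-3,7-diene (octalin): 1α-OPMB, 6α-OPMB, 8-OTBS enol ether, 10β-OTMS, 5β-H | C[Si](C)(C)O[C@]12[C@@H](OCc3ccc(OC)cc3)CC=C(C)[C@H]1[C@@H](OCc4ccc(OC)cc4)C=C(O[Si](C)(C)C(C)(C)C)C2 | intermediate
14 | tert-butyl diazoacetate | CC(C)(C)OC(=O)C=[N+]=[N-] | starting material
15 | 7β,8β-fused siloxycyclopropane tert-butyl ester (C11 epimers, both converge) | C[Si](C)(C)O[C@]12[C@@H](OCc3ccc(OC)cc3)CC=C(C)[C@H]1[C@@H](OCc4ccc(OC)cc4)[C@@H]5C(C(=O)OC(C)(C)C)[C@]5(O[Si](C)(C)C(C)(C)C)C2 | intermediate (not isolated)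
16 | tert-butyl 2-[1α,6α-bis(PMB-oxy)-10β-hydroxy-4-methyl-8-oxo-cis-octal-3-en-7β-yl]acetate | O[C@]12[C@@H](OCc3ccc(OC)cc3)CC=C(C)[C@H]1[C@@H](OCc4ccc(OC)cc4)[C@H](CC(=O)OC(C)(C)C)C(=O)C2 | intermediate
17 | 8β,10β-diol from 16 | O[C@]12[C@@H](OCc3ccc(OC)cc3)CC=C(C)[C@H]1[C@@H](OCc4ccc(OC)cc4)[C@H](CC(=O)OC(C)(C)C)[C@H](O)C2 | intermediate
18 | 8β-TES ether of 17 | O[C@]12[C@@H](OCc3ccc(OC)cc3)CC=C(C)[C@H]1[C@@H](OCc4ccc(OC)cc4)[C@H](CC(=O)OC(C)(C)C)[C@H](O[Si](CC)(CC)CC)C2 | intermediate
19 | 3β-bromo-4α-hydroxy bromohydrin of 18 | O[C@]12[C@@H](OCc3ccc(OC)cc3)C[C@H](Br)[C@@](C)(O)[C@H]1[C@@H](OCc4ccc(OC)cc4)[C@H](CC(=O)OC(C)(C)C)[C@H](O[Si](CC)(CC)CC)C2 | intermediate (not isolated)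
20 | cis-fused 3α,4α-epoxy-4β-methyldecalin-10β-ol: 1α-OPMB (1S), 5β-H, 6α-OPMB, 7β-CH2CO2tBu, 8β-OTES | O[C@]12[C@@H](OCc3ccc(OC)cc3)C[C@H]4O[C@@]4(C)[C@H]1[C@@H](OCc5ccc(OC)cc5)[C@H](CC(=O)OC(C)(C)C)[C@H](O[Si](CC)(CC)CC)C2 | intermediate
21 | (Z)-3α-hydroxy-4-methylcyclodec-4-en-10-one: 1α-OPMB (1S), 6α-OPMB, 7β-CH2CO2tBu, 8β-OTES | O=C1[C@@H](OCc2ccc(OC)cc2)C[C@@H](O)/C(C)=C\[C@@H](OCc2ccc(OC)cc2)[C@H](CC(=O)OC(C)(C)C)[C@H](O[Si](CC)(CC)CC)C1 | intermediate
22 | 3α-TBS ether of 21 | O=C1[C@@H](OCc2ccc(OC)cc2)C[C@@H](O[Si](C)(C)C(C)(C)C)/C(C)=C\[C@@H](OCc2ccc(OC)cc2)[C@H](CC(=O)OC(C)(C)C)[C@H](O[Si](CC)(CC)CC)C1 | intermediate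
23 | 10R tertiary carbinol (10β-methyl, 10α-OH; formed as its magnesium alkoxide) | O[C@@]1(C)[C@@H](OCc2ccc(OC)cc2)C[C@@H](O[Si](C)(C)C(C)(C)C)/C(C)=C\[C@@H](OCc2ccc(OC)cc2)[C@H](CC(=O)OC(C)(C)C)[C@H](O[Si](CC)(CC)CC)C1 | intermediate (not isolated)
24 | 10α-TMS ether of 23 | C[Si](C)(C)O[C@@]1(C)[C@@H](OCc2ccc(OC)cc2)C[C@@H](O[Si](C)(C)C(C)(C)C)/C(C)=C\[C@@H](OCc2ccc(OC)cc2)[C@H](CC(=O)OC(C)(C)C)[C@H](O[Si](CC)(CC)CC)C1 | intermediate
25 | Mannich base (C11 dimethylaminomethyl, C11 epimers) | C[Si](C)(C)O[C@@]1(C)[C@@H](OCc2ccc(OC)cc2)C[C@@H](O[Si](C)(C)C(C)(C)C)/C(C)=C\[C@@H](OCc2ccc(OC)cc2)[C@H](C(CN(C)C)C(=O)OC(C)(C)C)[C@H](O[Si](CC)(CC)CC)C1 | intermediate (not isolated)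
26 | trimethylammonium iodide of 25 | C[Si](C)(C)O[C@@]1(C)[C@@H](OCc2ccc(OC)cc2)C[C@@H](O[Si](C)(C)C(C)(C)C)/C(C)=C\[C@@H](OCc2ccc(OC)cc2)[C@H](C(C[N+](C)(C)C)C(=O)OC(C)(C)C)[C@H](O[Si](CC)(CC)CC)C1.[I-] | intermediate (not isolated)
27 | tert-butyl acrylate (C7 arm C(=CH2)CO2tBu) | C[Si](C)(C)O[C@@]1(C)[C@@H](OCc2ccc(OC)cc2)C[C@@H](O[Si](C)(C)C(C)(C)C)/C(C)=C\[C@@H](OCc2ccc(OC)cc2)[C@H](C(=C)C(=O)OC(C)(C)C)[C@H](O[Si](CC)(CC)CC)C1 | intermediate
28 | 1α,6α-diol of 27 | C[Si](C)(C)O[C@@]1(C)[C@@H](O)C[C@@H](O[Si](C)(C)C(C)(C)C)/C(C)=C\[C@@H](O)[C@H](C(=C)C(=O)OC(C)(C)C)[C@H](O[Si](CC)(CC)CC)C1 | intermediate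
29 | trans-fused 6α,12-olide (α-methylene lactone): 1α-OH, 3α-OTBS, 8β-OTES, 10α-OTMS | C[Si](C)(C)O[C@@]1(C)[C@@H](O)C[C@@H](O[Si](C)(C)C(C)(C)C)/C(C)=C\[C@H]2OC(=O)C(=C)[C@@H]2[C@H](O[Si](CC)(CC)CC)C1 | intermediate
30 | 1-ketone of 29 | C[Si](C)(C)O[C@@]1(C)C(=O)C[C@@H](O[Si](C)(C)C(C)(C)C)/C(C)=C\[C@H]2OC(=O)C(=C)[C@@H]2[C@H](O[Si](CC)(CC)CC)C1 | intermediate
31 | 8β,10α-diol (3α-OTBS) | O[C@@]1(C)C(=O)C[C@@H](O[Si](C)(C)C(C)(C)C)/C(C)=C\[C@H]2OC(=O)C(=C)[C@@H]2[C@H](O)C1 | intermediate
32 | isovaleryl chloride | CC(C)CC(Cl)=O | starting material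
33 | 8β-isovalerate 3α-TBS ether | O[C@@]1(C)C(=O)C[C@@H](O[Si](C)(C)C(C)(C)C)/C(C)=C\[C@H]2OC(=O)C(=C)[C@@H]2[C@H](OC(=O)CC(C)C)C1 | intermediate
34 | CNP0406522.1 (3R,6R,7R,8R,10R; 4Z) | C=C1C(=O)O[C@@H]2/C=C(/C)[C@H](O)CC(=O)[C@](C)(O)C[C@@H](OC(=O)CC(C)C)[C@@H]12 | target

Total step count: 22. Longest linear sequence: 22 steps (1 → 34); 2, 5, 14 and 32 each enter in a single step.

Steps most likely to fail

1. Step 13 (key step). The fragmentation may be slow because the reacting geometry is strained and the epoxide C–O bond cannot reach a full anti alignment with C5–C10. Side processes would then be epoxide opening by another pathway or epimerisation of C1 next to the new ketone. Fallback, a radical cleavage of the same bond, setting out from 20 and coming back at 21: PhI(OAc)2 and iodine under visible light would turn the C10 hydroxyl into its hypoiodite and then the C10 alkoxy radical. β-Scission of C5–C10 gives the C10 ketone and a C5 radical next to the epoxide, which opens C4–O to the C4=C5 alkene and a C3 alkoxy radical. That radical is held as its hypoiodite and reduced to the C3 alcohol on Na2S2O3 work-up. This path has no anti-alignment requirement but is not stereospecific, so any E isomer would have to be separated; it makes no new compound (F0).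

2. Step 12. Facial selectivity may be poor in bromonium formation or opening, or the bromonium ion may be captured by the C1 ether oxygen; either would give the β-epoxide (and then the E alkene) or a bridged ether. Fallback by epoxide inversion, setting out from 18 and coming back at 20: mCPBA attacks the convex face and gives the 3β,4β-epoxide F1. Dilute HClO4 in aqueous THF opens it at the tertiary C4 from the α face to the 3β,4α-diol F2. MsCl and pyridine sulfonylate only the secondary C3 hydroxyl to give the 3β-mesylate F3, and K2CO3 in MeOH closes the C4 alkoxide onto C3 with inversion to 20.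

3. Step 3. Enantio- or regiocontrol may erode, or the acid-labile diene may be lost to the cationic Lewis acid. Fallback with a two-point-binding dienophile, setting out from 4 and coming back at 6: the fumarate half-imide 3-[(E)-3-(methoxycarbonyl)acryloyl]oxazolidin-2-one F4 (from monomethyl fumarate chloride and lithiated oxazolidin-2-one) reacts with 4 under [Cu((R,R)-tBu-box)](SbF6)2 catalysis. The chelated imide is endo and directs C9 to the ester-bearing carbon, giving the imide adduct F5. AlMe3 with MeONHMe·HCl converts the imide into the Weinreb amide F6, and MeMgBr at −78 → 0 °C gives the methyl ketone 6.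

Further compounds

F0 | step 13 | none | none
F1 | step 12 | 3β,4β-epoxide (C3/C4 epimer of 20) | O[C@]12[C@@H](OCc3ccc(OC)cc3)C[C@@H]4O[C@]4(C)[C@H]1[C@@H](OCc5ccc(OC)cc5)[C@H](CC(=O)OC(C)(C)C)[C@H](O[Si](CC)(CC)CC)C2
F2 | step 12 | 3β,4α-diol | O[C@]12[C@@H](OCc3ccc(OC)cc3)C[C@H](O)[C@@](C)(O)[C@H]1[C@@H](OCc5ccc(OC)cc5)[C@H](CC(=O)OC(C)(C)C)[C@H](O[Si](CC)(CC)CC)C2
F3 | step 12 | 3β-mesylate of F2 | O[C@]12[C@@H](OCc3ccc(OC)cc3)C[C@H](OS(C)(=O)=O)[C@@](C)(O)[C@H]1[C@@H](OCc5ccc(OC)cc5)[C@H](CC(=O)OC(C)(C)C)[C@H](O[Si](CC)(CC)CC)C2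
F4 | step 3 | 3-[(E)-3-(methoxycarbonyl)acryloyl]oxazolidin-2-one | COC(=O)/C=C/C(=O)N1CCOC1=O
F5 | step 3 | imide Diels–Alder adduct (C5 acyl-oxazolidinone in place of acetyl) | COC(=O)[C@@H]1[C@@H](C(=O)N2CCOC2=O)[C@@H](OCc2ccc(OC)cc2)C=C(O[Si](C)(C)C(C)(C)C)C1
F6 | step 3 | Weinreb amide from F5 | COC(=O)[C@@H]1[C@@H](C(=O)N(C)OC)[C@@H](OCc2ccc(OC)cc2)C=C(O[Si](C)(C)C(C)(C)C)C1
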